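## Structural features

Compound 17 is an achiral chain of five benzene rings, lettered A to E from the 2,4,6-trihydroxyphenoxy end, joined by four diaryl ether oxygens and carrying thirteen free phenolic hydroxyls; it has no stereocenter and no ring other than the five arenes. Ring A is a phloroglucinol bound through the oxygen on C2, and ring B carries that oxygen at C1 between two C–H positions, hydroxyls at C3 and C5, and the oxygen to ring C at C4. Ring C is pentaoxygenated, with the oxygen to ring B on C1, the oxygen to ring D on C2, hydroxyls on C3 to C5 and a single hydrogen on C6. Ring D carries the oxygen from ring C at C1, hydroxyls at C3 and C4 and the oxygen to ring E at C5, and ring E is a 3,4,5-trihydroxyphenyl group bound at C1. The fragile part is the free polyphenol itself: the pyrogallol arrays of rings C and E, the catechol of ring D and the hydroquinone-like ring B are oxidised by air, fastest in base, so every hydroxyl has to stay masked until the last step. The real difficulty lies in the four C–O–C bonds between electron-rich rings, three of which (at ring A C2, ring B C4 and ring C C2) sit on a carbon flanked by two oxygenated carbons, which slows the usual aryl ether couplings. Thirteen near-equivalent hydroxyls also leave no room for late differentiation, so each oxygen must arrive in its final place. The key step exploits the fact that C1 of ring D and C1 of ring E are para to the middle oxygen of a 3,4,5-trioxygenated ring and flanked by C–H on both sides, which is the place of the carboxyl carbon in gallic acid, so that rings D and E with their two ether oxygens amount to a meta-digalloyl ester with both carbonyl carbons taken out.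

## Logic of the disconnections

17 to 16. The thirteen O–H bonds are traced back to O–CH3 bonds. The free polyphenol cannot be carried through any coupling, whereas 16 is a stable compound that can be chromatographed. The demand on the forward step is cleavage of thirteen alkyl–oxygen bonds without touching the four aryl–oxygen–aryl bonds, and isolation of 17 without oxidation.

16 to 15. The bond from the ring C oxygen (on C2) to ring D C1 and the bond from the ring D oxygen (on C5) to ring E C1 are cut, and a carbonyl carbon is placed in each gap. Two diaryl ethers, one of them at the most crowded oxygen of the molecule, become two aryl esters that ordinary acylation can make. The forward step must extrude CO from both esters, insert the metal into the acyl C–O bond and not the aryl C–O bond, and leave methyl ethers and diaryl ethers alone.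

15 to 10 and 13 (through 14). The acyl C–O bond at ring C is cut. This is the convergent point: a three-ring phenol and a two-ring acid of similar size. The forward step must acylate a phenol with two ortho substituents while the aryl ester already present in the acid partner stays intact.

13 to 11 and 12. The ester bond between the ring D oxygen and the ring E carbonyl is cut, which leads to 11 and 12, both purchasable. The forward step must acylate the phenol of 11 in the presence of its free carboxyl group.

10 to 8 (through 9). The C2–O bond of ring C is exchanged for a C2–CHO bond. The formyl group is a masked hydroxyl that cannot interfere with ether formation, and it activates the neighbouring carbon for the next disconnection. The forward step needs aryl migration in a peracid oxidation and a peracid that spares the electron-rich rings.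

8 to 5 and 7. The B–C ether is cut between the oxygen and ring C C1. The oxygen stays on ring B, where it is flanked by two methoxy groups. The electrophilic carbon lies on ring C, with a hydrogen on one side and the activating formyl group on the other. The forward step is a copper-catalysed coupling of a phenol with two ortho substituents.

7 to 6. The C–CHO bond is cut. In 6 the two open positions are equivalent, so the formylation can give only one isomer.

5 to 3 (through 4), and 3 to 1 and 2. The same tactic is used for ring B. The C4 hydroxyl comes from a formyl group, and the A–B ether is cut between the oxygen and ring B C1. The oxygen remains on 1, and the bromide of 2 is para to the formyl group and flanked by C–H, the easiest carbon in the molecule for an ether coupling.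

## Other disconnections considered

Alternative 1: Ring A is built last by a double Claisen condensation.

The cut removes the two C–C bonds of ring A that join the hydroxyl-bearing carbons next to the ether carbon to the two unsubstituted ring carbons. It leads back to the aryloxymalonate A1, which is the ring B–C–D–E tetramer with an O–CH(CO2Me)2 group on ring B C1, and to dimethyl 3-oxopentanedioate A2. In the forward key step the bis-enolate of A2 (NaOMe or Mg(OMe)2, heat) is acylated twice by the malonate esters of A1 and closes ring A as the phloroglucinol diester A3. Saponification, double decarboxylation and cleavage of ten methyl ethers follow.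

In its favour, the reaction class is old and metal-free. The ether oxygen flanked by two hydroxyls arrives without a coupling at an oxidation-prone 2,6-dioxygenated phenol, and ring A comes out unprotected.

Against it, the cut addresses the easiest of the four ethers. In the chosen plan the A–B bond is made in step 1 at an unhindered, formyl-activated carbon. The B–C, C–D and D–E bonds remain, so all the work of assembling A1 from four rings, and an O-alkylation on top, still stands. The α-aryloxy malonate A1 is a branched, sluggish acceptor, and self-condensation of A2 competes.

In comparison, on structure it solves one ether where the key step of the chosen plan solves two. On mechanism it is the better of the two, since every step is of a known type while step 8 is not. It also has three fewer methyl ethers to cleave. On step economy it is worse, because the tetramer synthesis, alkylation, condensation and decarboxylation add up to more steps.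

Alternative 2: Ring C is built last by a Danheiser-type benzannulation.

The cut takes ring C apart into the ring D–E 2-aryloxy-3,4-dimethoxycyclobutenone A4 and the ring A–B aryl ethynyl ether A5. In the forward key step, heating causes 4π ring opening of A4, and the ketene function so formed adds (2+2) to A5. A second 4π opening and a 6π closure then give the phenol A6. Net, two new C–C bonds are formed, and a third ring bond is broken in the first opening and re-formed in the closure. The free hydroxyl ends up next to the ring C hydrogen.

In its favour, the substitution pattern of the pentaoxygenated ring follows from the polarity of ketene and ynol ether. Both crowded ether oxygens of ring C are brought in on sp and sp2 carbons of small precursors, so no coupling at a congested aromatic carbon is needed for the B–C or C–D ether. On this point it is better than the chosen plan, whose step 4 is a hindered copper coupling. The reaction is thermal and of a known class.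

Against it, both partners are laborious. A5 needs ethynylation of a di-ortho-substituted phenol with strong base. A4 needs a four-membered ring with three different oxygen substituents and one reduced carbon, which means several steps with regiochemical control. The D–E ether still has to be made separately. The ketene function, loaded with oxygen donors, is a weaker electrophile and may oligomerise before it meets A5.

In comparison, on structure it builds a ring and three ring bonds where the chosen plan builds two C–O bonds. On mechanism it rests on a known pericyclic cascade, although untested with such oxygen-rich partners, so it is ahead in precedent. On step economy it is longer than nine steps. It is equal in ending with a global demethylation, with twelve ethers instead of thirteen.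

Alternative 3: Four hydroxyls are unmasked at once from formyl groups.

The cut traces the C4 hydroxyls of rings A, C, D and E back to formyl groups. The pentameric tetra-aldehyde A7 would be assembled by SNAr reactions in which each formyl group activates a para or ortho leaving group. In the forward key step a peracid converts the four aldehyde groups of A7 into aryl formate groups by aryl migration, and K2CO3 in methanol frees the nonamethyl ether A8.

In its favour, each formyl group works twice, as activator and as masked hydroxyl. SNAr etherification is metal-free, and Baeyer–Villiger oxidation of 2,6-dioxygenated benzaldehydes is dependable. Only nine ethers remain to be cleaved, and every reaction type is known. The chosen route uses the same tactic on a small scale in steps 1, 2, 4 and 5, so on those bonds the two plans are equal.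

Against it, ring B has no formyl group, and the ring C oxygen at C2 is meta to the ring C formyl group. Those positions must therefore react as nucleophiles, one of them a crowded 2,6-dimethoxyphenoxide and the other a hydroxyl that must first be differentiated. Formyl-bearing phenoxides are weak nucleophiles. Methoxy groups ortho or para to a formyl group can themselves be displaced at the temperatures needed. Ring D needs two SNAr events with distinguishable leaving groups. Four peracid oxidations must go to completion beside the electron-rich ring B of A7.

In comparison, on structure it covers all four ethers with one idea. On mechanism it is better founded than the chosen key step. On step economy it is likely longer, because each ring of A7 needs its own pattern of fluorine and formyl groups, where the chosen plan uses commercial gallates for rings D and E.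

Key step: step 8

Remarks on the chemistry
- Compounds 1, 2, 6, 11 and 12 are taken as purchasable.
- Compounds 15 and 16 map onto 17 ring by ring and atom for atom; no structure in the plan needs correcting.
- Methyl is kept as the only protecting group. Aryl methyl ethers on simple benzene rings offer zerovalent nickel no reactive C–O bond, whereas benzyl, silyl or acyl groups would.
- For step 8 the thiophene-bridged relative of 1,2-bis(dicyclohexylphosphino)ethane is chosen, because it is the ligand of the closest known reaction class.

## Route

Step 1
Reactants: 1 2,4,6-trimethoxyphenol; 2 4-bromo-2,6-dimethoxybenzaldehyde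
Product: 3 2,6-dimethoxy-4-(2,4,6-trimethoxyphenoxy)benzaldehyde
Conditions: CuI (10 mol %), picolinic acid (20 mol %), K3PO4, DMSO, 90 °C, argon
Reagents that add atoms: none
Why: Ullmann-type copper-catalysed diaryl ether synthesis; the bromide of 2 is para to the formyl group and flanked by C–H, so even the di-ortho-substituted phenoxide of 1 should couple, and the non-enolisable aldehyde tolerates K3PO4.

Step 2
Reactants: 3 2,6-dimethoxy-4-(2,4,6-trimethoxyphenoxy)benzaldehyde
Product: 5 2,6-dimethoxy-4-(2,4,6-trimethoxyphenoxy)phenol, via aryl formate 4 (not isolated)
Conditions: mCPBA, NaHCO3, CH2Cl2, 0 °C to rt; aq. Na2S2O3 wash; then K2CO3, MeOH, rt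
Reagents that add atoms: 3-chloroperbenzoic acid (mCPBA), OOC(=O)c1cccc(Cl)c1
Why: Baeyer–Villiger oxidation; the ring B carbon flanked by two methoxy groups and para to an aryloxy group migrates in preference to hydrogen, and methanolysis of the formate frees the phenol; the peracid is destroyed before the phenol is set free.

Step 3
Reactants: 6 5-bromo-1,2,3-trimethoxybenzene
Product: 7 6-bromo-2,3,4-trimethoxybenzaldehyde
Conditions: Cl2CHOMe, TiCl4, CH2Cl2, −20 to 0 °C; ice-cold aq. HCl
Reagents that add atoms: dichloromethyl methyl ether, COC(Cl)Cl (formyl carbon); water, O (formyl oxygen, on hydrolysis of the α-chloro ether)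
Why: Rieche formylation (Friedel–Crafts type); the two open positions of 6 are equivalent and are ortho and para to methoxy groups, so a single isomer should form, with the formyl group next to the bromide.

Step 4
Reactants: 5 2,6-dimethoxy-4-(2,4,6-trimethoxyphenoxy)phenol; 7 6-bromo-2,3,4-trimethoxybenzaldehyde
Product: 8 6-[2,6-dimethoxy-4-(2,4,6-trimethoxyphenoxy)phenoxy]-2,3,4-trimethoxybenzaldehyde
Conditions: CuI (20 mol %), picolinic acid (40 mol %), K3PO4, DMSO, 110 °C, argon
Reagents that add atoms: none
Why: Ullmann-type copper-catalysed coupling of a hindered phenol; the ortho formyl group of 7 activates the C–Br bond and can hold the copper, which offsets the two ortho methoxy groups of the phenoxide, and the bromide carbon has a hydrogen on its other side.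

Step 5
Reactants: 8 6-[2,6-dimethoxy-4-(2,4,6-trimethoxyphenoxy)phenoxy]-2,3,4-trimethoxybenzaldehyde
Product: 10 6-[2,6-dimethoxy-4-(2,4,6-trimethoxyphenoxy)phenoxy]-2,3,4-trimethoxyphenol, via aryl formate 9 (not isolated)
Conditions: mCPBA, NaHCO3, CH2Cl2, 0 °C to rt; aq. Na2S2O3 wash; then K2CO3, MeOH, rt
Reagents that add atoms: 3-chloroperbenzoic acid (mCPBA), OOC(=O)c1cccc(Cl)c1
Why: Baeyer–Villiger oxidation as in step 2; the ring C carbon carrying the formyl group lies between a methoxy and an aryloxy group and should migrate readily, giving the one free hydroxyl of ring C exactly at C2.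

Step 6
Reactants: 11 3-hydroxy-4,5-dimethoxybenzoic acid; 12 3,4,5-trimethoxybenzoyl chloride
Product: 13 3,4-dimethoxy-5-(3,4,5-trimethoxybenzoyloxy)benzoic acid
Conditions: NaOH (2.0 equiv), H2O–acetone, 0 °C; then aq. HCl to pH 2
Reagents that add atoms: none
Why: Schotten–Baumann acylation as in the classical depside synthesis; in the dianion of 11 the phenoxide is far more nucleophilic than the carboxylate, and the cold, exactly neutralised medium spares the new aryl ester.

Step 7
Reactants: 13 3,4-dimethoxy-5-(3,4,5-trimethoxybenzoyloxy)benzoic acid; 10 6-[2,6-dimethoxy-4-(2,4,6-trimethoxyphenoxy)phenoxy]-2,3,4-trimethoxyphenol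
Product: 15 6-[2,6-dimethoxy-4-(2,4,6-trimethoxyphenoxy)phenoxy]-2,3,4-trimethoxyphenyl 3,4-dimethoxy-5-(3,4,5-trimethoxybenzoyloxy)benzoate, via depside acid chloride 14 (not isolated)
Conditions: (COCl)2, DMF (cat.), CH2Cl2, 0 °C to rt, volatiles removed; then 10, Et3N, DMAP (cat.), CH2Cl2, 0 °C to rt
Reagents that add atoms: none
Why: acid chloride formation followed by DMAP-catalysed acylation of a hindered phenol; the acyl chloride is far more electrophilic than the aryl ester inside 14, so no transacylation is expected, and excess chlorinating agent is removed before the electron-rich 10 is added.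

Step 8
Reactants: 15 6-[2,6-dimethoxy-4-(2,4,6-trimethoxyphenoxy)phenoxy]-2,3,4-trimethoxyphenyl 3,4-dimethoxy-5-(3,4,5-trimethoxybenzoyloxy)benzoate
Product: 16 2-{4-[2-(3,4-dimethoxy-5-(3,4,5-trimethoxyphenoxy)phenoxy)-3,4,5-trimethoxyphenoxy]-3,5-dimethoxyphenoxy}-1,3,5-trimethoxybenzene
Conditions: Ni(C8H12)2 (30 mol %), 3,4-bis(dicyclohexylphosphino)thiophene (60 mol %), K3PO4 (1.5 equiv), m-xylene (0.02 M), 160 °C, slow argon sweep through a reflux condenser
Reagents that add atoms: none
Why: Proposed new method: zerovalent nickel on the cis-chelating, electron-rich bisphosphine should add across the acyl C–O bond of each aryl ester of 15 to give an acyl(aryloxo) complex of divalent nickel, CO then de-inserts to an aryl(aryloxo)nickel species and C–O reductive elimination releases the diaryl ether while CO leaves with the argon stream; the closest known reaction type is the nickel- or palladium-catalysed decarbonylative etherification of aryl esters, established mainly for azine carboxylates with this ligand class, and its use on two electron-rich benzoate-type esters in one molecule is new. The two events are independent, so whichever ester reacts first, the half-reacted material is carried on to 16. No ring closes and no stereocenter forms. The step needs insertion into the acyl C–O bonds and not the aryl C–O bonds: both carbonyl carbons hang on ring carbons flanked only by C–H and are open to the metal, whereas the ester oxygen on ring C lies between an aryloxy and a methoxy group and that on ring D next to a methoxy group, and no ring is a fused arene of the kind that favours aryl C–O insertion. The same feature helps reductive elimination: the nickel-bound carbons of rings D and E have no ortho substituent, are meta to two oxygens and para to a methoxy group twisted out of conjugation by its neighbours, and the partner aryloxides are electron-rich. Complete loss of CO at both esters is served by the open system and the temperature, and exchange of aryloxide between nickel centres, which would scramble the two different ethers, is held back by high dilution. The thirteen methyl ethers and the two existing diaryl ethers offer only unactivated aryl C–O bonds, which zerovalent nickel should not cleave without a hydride source or an organometallic partner.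

Step 9
Reactants: 16 2-{4-[2-(3,4-dimethoxy-5-(3,4,5-trimethoxyphenoxy)phenoxy)-3,4,5-trimethoxyphenoxy]-3,5-dimethoxyphenoxy}-1,3,5-trimethoxybenzene
Product: 17 2-{4-[2-(3,4-dihydroxy-5-(3,4,5-trihydroxyphenoxy)phenoxy)-3,4,5-trihydroxyphenoxy]-3,5-dihydroxyphenoxy}benzene-1,3,5-triol
Conditions: BBr3 (excess), CH2Cl2, −78 °C to rt, argon; MeOH, then degassed H2O; Sephadex LH-20 under argon
Reagents that add atoms: none
Why: Lewis acid ether cleavage with BBr3; boron binds each methoxy oxygen and bromide attacks the methyl carbon, while the diaryl ether oxygens have no sp3 carbon to lose and persist; hydrolysis of the aryl borates gives the thirteen hydroxyls.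

## Compound list

1 | 2,4,6-trimethoxyphenol | COc1cc(OC)c(O)c(OC)c1 | starting material
2 | 4-bromo-2,6-dimethoxybenzaldehyde | COc1cc(Br)cc(OC)c1C=O | starting material
3 | 2,6-dimethoxy-4-(2,4,6-trimethoxyphenoxy)benzaldehyde | COc1cc(OC)c(Oc2cc(OC)c(C=O)c(OC)c2)c(OC)c1 | intermediate
4 | 2,6-dimethoxy-4-(2,4,6-trimethoxyphenoxy)phenyl formate | COc1cc(OC)c(Oc2cc(OC)c(OC=O)c(OC)c2)c(OC)c1 | intermediate
5 | 2,6-dimethoxy-4-(2,4,6-trimethoxyphenoxy)phenol | COc1cc(OC)c(Oc2cc(OC)c(O)c(OC)c2)c(OC)c1 | intermediate
6 | 5-bromo-1,2,3-trimethoxybenzene | COc1cc(Br)cc(OC)c1OC | starting material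
7 | 6-bromo-2,3,4-trimethoxybenzaldehyde | COc1cc(Br)c(C=O)c(OC)c1OC | intermediate
8 | 6-[2,6-dimethoxy-4-(2,4,6-trimethoxyphenoxy)phenoxy]-2,3,4-trimethoxybenzaldehyde | COc1cc(OC)c(Oc2cc(OC)c(Oc3cc(OC)c(OC)c(OC)c3C=O)c(OC)c2)c(OC)c1 | intermediate
9 | 6-[2,6-dimethoxy-4-(2,4,6-trimethoxyphenoxy)phenoxy]-2,3,4-trimethoxyphenyl formate | COc1cc(OC)c(Oc2cc(OC)c(Oc3cc(OC)c(OC)c(OC)c3OC=O)c(OC)c2)c(OC)c1 | intermediate
10 | 6-[2,6-dimethoxy-4-(2,4,6-trimethoxyphenoxy)phenoxy]-2,3,4-trimethoxyphenol | COc1cc(OC)c(Oc2cc(OC)c(Oc3cc(OC)c(OC)c(OC)c3O)c(OC)c2)c(OC)c1 | intermediate
11 | 3-hydroxy-4,5-dimethoxybenzoic acid | COc1cc(cc(O)c1OC)C(O)=O | starting material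
12 | 3,4,5-trimethoxybenzoyl chloride | COc1cc(cc(OC)c1OC)C(Cl)=O | starting material
13 | 3,4-dimethoxy-5-(3,4,5-trimethoxybenzoyloxy)benzoic acid | COc1cc(cc(OC(=O)c2cc(OC)c(OC)c(OC)c2)c1OC)C(O)=O | intermediate
14 | 3,4-dimethoxy-5-(3,4,5-trimethoxybenzoyloxy)benzoyl chloride | COc1cc(cc(OC(=O)c2cc(OC)c(OC)c(OC)c2)c1OC)C(Cl)=O | intermediate
15 | 6-[2,6-dimethoxy-4-(2,4,6-trimethoxyphenoxy)phenoxy]-2,3,4-trimethoxyphenyl 3,4-dimethoxy-5-(3,4,5-trimethoxybenzoyloxy)benzoate | COc1cc(OC)c(Oc2cc(OC)c(Oc3cc(OC)c(OC)c(OC)c3OC(=O)c3cc(OC)c(OC)c(OC(=O)c4cc(OC)c(OC)c(OC)c4)c3)c(OC)c2)c(OC)c1 | intermediate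
16 | 2-{4-[2-(3,4-dimethoxy-5-(3,4,5-trimethoxyphenoxy)phenoxy)-3,4,5-trimethoxyphenoxy]-3,5-dimethoxyphenoxy}-1,3,5-trimethoxybenzene (tridecamethyl ether of 17) | COc1cc(OC)c(Oc2cc(OC)c(Oc3cc(OC)c(OC)c(OC)c3Oc3cc(OC)c(OC)c(Oc4cc(OC)c(OC)c(OC)c4)c3)c(OC)c2)c(OC)c1 | intermediate
17 | 2-{4-[2-(3,4-dihydroxy-5-(3,4,5-trihydroxyphenoxy)phenoxy)-3,4,5-trihydroxyphenoxy]-3,5-dihydroxyphenoxy}benzene-1,3,5-triol | Oc1cc(O)c(Oc2cc(O)c(Oc3cc(O)c(O)c(O)c3Oc3cc(O)c(O)c(Oc4cc(O)c(O)c(O)c4)c3)c(O)c2)c(O)c1 | target

## Step count and least certain steps

Total step count: 9. Longest linear sequence: 7 steps (steps 1, 2, 4, 5, 7, 8 and 9). Step 3 and step 6 are side branches.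

Step 8 (key step, proposed new method). Stalling of the catalytic cycle is the most likely failure. Electron-rich aroyl esters add slowly to zerovalent nickel, CO de-insertion from an electron-rich aroyl group is slow, and retained CO turns the catalyst into inert carbonyl complexes. Exchange of aryloxide between nickel centres would scramble the C–D and D–E ethers, and protonation of the aryl–nickel bond by traces of water would end the cycle without C–O bond formation. Changing the ligand to 1,2-bis(dicyclohexylphosphino)ethane or the metal source to Pd(OAc)2 would be a change of conditions only. The fallback uses known copper chemistry; it sets out from 10, leaves 15 aside and comes back to the route at 16. Commercial 5-bromo-2,3-dimethoxybenzaldehyde would be oxidised with mCPBA to 5-bromo-2,3-dimethoxyphenyl formate F1, and cleavage of F1 with K2CO3 in MeOH would give 5-bromo-2,3-dimethoxyphenol F2. Chan–Lam coupling of F2 with 3,4,5-trimethoxyphenylboronic acid, mediated by Cu(OAc)2 with pyridine in CH2Cl2 under air, would give 5-bromo-1,2-dimethoxy-3-(3,4,5-trimethoxyphenoxy)benzene F3; the C–Br bond is inert under these oxidative conditions. An Ullmann-type coupling of 10 with F3, using CuI, picolinic acid and K3PO4 in DMSO at 110 °C, would then form the C–D ether at a bromide carbon flanked only by C–H and give 16.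

Step 4. Slow C–O bond formation between a phenoxide with two ortho methoxy groups and an ortho-substituted bromide is the main risk. It leaves time for reductive loss of bromine from 7 and for oxidation of the electron-rich phenoxide of 5 by traces of air. The fallback uses no metal in the bond-forming event; it sets out from 5 and comes back at 8. Rieche formylation of commercial 5-fluoro-1,2,3-trimethoxybenzene would give 6-fluoro-2,3,4-trimethoxybenzaldehyde F4. SNAr of the phenoxide of 5 on F4, with Cs2CO3 in DMSO at 120 to 140 °C, would give 8. The ortho formyl group stabilises the anionic adduct, and the small fluoride eases approach of the crowded nucleophile. The para methoxy group makes forcing conditions likely.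

Step 5. Peracid attack on the electron-rich rings A and B, leading to ring hydroxylation and quinone formation, may compete with the Baeyer–Villiger event, because 8 carries three polyalkoxy rings. The fallback moves the oxidation to the monomer; it sets out from 7, uses 5 and comes back at 10. Baeyer–Villiger oxidation of 7 would give 6-bromo-2,3,4-trimethoxyphenyl formate F5, and methanolysis of F5 would give 6-bromo-2,3,4-trimethoxyphenol F6. Benzylation of F6 with benzyl bromide and K2CO3 in DMF would give 2-(benzyloxy)-1-bromo-3,4,5-trimethoxybenzene F7. Ullmann-type coupling of F7 with 5, using CuI, picolinic acid and K3PO4 in DMSO, would give 1-(benzyloxy)-6-[2,6-dimethoxy-4-(2,4,6-trimethoxyphenoxy)phenoxy]-2,3,4-trimethoxybenzene F8. Hydrogenolysis of F8 with H2 over Pd on carbon in EtOAc would then give 10. The coupling of F7 is harder than step 4 because the formyl activation is gone, which is the price of keeping peracid away from the trimer.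

Step 6. Acylation at the carboxylate would give a mixed anhydride, which can pass the ring D acyl group to another phenoxide and start oligomeric depsides; hydrolysis of the new aryl ester by hydroxide is the second risk. The fallback protects the carboxyl group; it sets out from 11 and comes back at 13. Alkylation of the carboxylate alone, with benzyl bromide and KHCO3 in DMF, would give benzyl 3-hydroxy-4,5-dimethoxybenzoate F9. Acylation of F9 with 12, Et3N and DMAP in CH2Cl2 would give benzyl 3,4-dimethoxy-5-(3,4,5-trimethoxybenzoyloxy)benzoate F10. Hydrogenolysis of F10 with H2 over Pd on carbon in EtOAc would free 13 without touching the aryl ester.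

Step 9. Cleavage of some of the thirteen ethers may stay incomplete once the partly demethylated borates precipitate, and the pyrogallol-rich product may be oxidised by air during isolation. The fallback isolates the product through a stable derivative; it sets out from 16 and comes back at 17. The crude product of the BBr3 treatment would be acetylated without purification, with acetic anhydride in pyridine, to the tridecaacetate of 17 F11. F11 can be chromatographed in air and separated from under-demethylated material, which can be returned to BBr3. Deacetylation of F11 under argon, with catalytic NaOMe in degassed MeOH followed by an acidic resin, would release 17.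

## Further compounds

F1 | step 8 | 5-bromo-2,3-dimethoxyphenyl formate | COc1cc(Br)cc(OC=O)c1OC
F2 | step 8 | 5-bromo-2,3-dimethoxyphenol | COc1cc(Br)cc(O)c1OC
F3 | step 8 | 5-bromo-1,2-dimethoxy-3-(3,4,5-trimethoxyphenoxy)benzene | COc1cc(Br)cc(Oc2cc(OC)c(OC)c(OC)c2)c1OC
F4 | step 4 | 6-fluoro-2,3,4-trimethoxybenzaldehyde | COc1cc(F)c(C=O)c(OC)c1OC
F5 | step 5 | 6-bromo-2,3,4-trimethoxyphenyl formate | COc1cc(Br)c(OC=O)c(OC)c1OC
F6 | step 5 | 6-bromo-2,3,4-trimethoxyphenol | COc1cc(Br)c(O)c(OC)c1OC
F7 | step 5 | 2-(benzyloxy)-1-bromo-3,4,5-trimethoxybenzene | COc1cc(Br)c(OCc2ccccc2)c(OC)c1OC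
F8 | step 5 | 1-(benzyloxy)-6-[2,6-dimethoxy-4-(2,4,6-trimethoxyphenoxy)phenoxy]-2,3,4-trimethoxybenzene | COc1cc(OC)c(Oc2cc(OC)c(Oc3cc(OC)c(OC)c(OC)c3OCc3ccccc3)c(OC)c2)c(OC)c1
F9 | step 6 | benzyl 3-hydroxy-4,5-dimethoxybenzoate | COc1cc(cc(O)c1OC)C(=O)OCc1ccccc1
F10 | step 6 | benzyl 3,4-dimethoxy-5-(3,4,5-trimethoxybenzoyloxy)benzoate | COc1cc(cc(OC(=O)c2cc(OC)c(OC)c(OC)c2)c1OC)C(=O)OCc1ccccc1
F11 | step 9 | tridecaacetate of 17 | CC(=O)Oc1cc(OC(C)=O)c(Oc2cc(OC(C)=O)c(Oc3cc(OC(C)=O)c(OC(C)=O)c(OC(C)=O)c3Oc3cc(OC(C)=O)c(OC(C)=O)c(Oc4cc(OC(C)=O)c(OC(C)=O)c(OC(C)=O)c4)c3)c(OC(C)=O)c2)c(OC(C)=O)c1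
A1 | alternative 1 | dimethyl 2-{4-[2-(3,4-dimethoxy-5-(3,4,5-trimethoxyphenoxy)phenoxy)-3,4,5-trimethoxyphenoxy]-3,5-dimethoxyphenoxy}malonate | COC(=O)C(Oc1cc(OC)c(Oc2cc(OC)c(OC)c(OC)c2Oc2cc(OC)c(OC)c(Oc3cc(OC)c(OC)c(OC)c3)c2)c(OC)c1)C(=O)OC
A2 | alternative 1 | dimethyl 3-oxopentanedioate | COC(=O)CC(=O)CC(=O)OC
A3 | alternative 1 | dimethyl 2,4,6-trihydroxy-5-aryloxybenzene-1,3-dicarboxylate carrying rings B to E | COC(=O)c1c(O)c(C(=O)OC)c(O)c(Oc2cc(OC)c(Oc3cc(OC)c(OC)c(OC)c3Oc3cc(OC)c(OC)c(Oc4cc(OC)c(OC)c(OC)c4)c3)c(OC)c2)c1O
A4 | alternative 2 | 2-[3,4-dimethoxy-5-(3,4,5-trimethoxyphenoxy)phenoxy]-3,4-dimethoxycyclobut-2-en-1-one | COC1C(=O)C(Oc2cc(OC)c(OC)c(Oc3cc(OC)c(OC)c(OC)c3)c2)=C1OC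
A5 | alternative 2 | 2-ethynyloxy-1,3-dimethoxy-5-(2,4,6-trimethoxyphenoxy)benzene | C#COc1c(OC)cc(Oc2c(OC)cc(OC)cc2OC)cc1OC
A6 | alternative 2 | dodecamethyl ether of 17 with the ring C hydroxyl at C5 free | COc1cc(OC)c(Oc2cc(OC)c(Oc3cc(O)c(OC)c(OC)c3Oc3cc(OC)c(OC)c(Oc4cc(OC)c(OC)c(OC)c4)c3)c(OC)c2)c(OC)c1
A7 | alternative 3 | pentameric tetra-aldehyde (formyl groups at C4 of rings A, C, D and E) | O=Cc1cc(OC)c(Oc2cc(OC)c(Oc3cc(OC)c(C=O)c(OC)c3Oc3cc(OC)c(C=O)c(Oc4cc(OC)c(C=O)c(OC)c4)c3)c(OC)c2)c(OC)c1
A8 | alternative 3 | nonamethyl ether of 17 with free hydroxyls at C4 of rings A, C, D and E | Oc1cc(OC)c(Oc2cc(OC)c(Oc3cc(OC)c(O)c(OC)c3Oc3cc(OC)c(O)c(Oc4cc(OC)c(O)c(OC)c4)c3)c(OC)c2)c(OC)c1
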